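The route rests on building ring A from two chain-bearing pieces instead of substituting a phloroglucinol. The feature exploited is that ring A is fully substituted, with geranyl at C6, prenyl at C8 and three oxygens (O1, O5, O7) of which O1 and O5 must be told apart for closure of ring C. Heating racemic 3-ethoxy-4-geranylcyclobutenone 9 with prenyl-bearing siloxyalkyne 14 runs a 4π-opening, [2+2], 4π-opening, 6π-closure cascade that forms C7–C8 and C4a–C8a and gives a phenol with O7–H, O1–Si, O5–Et and only C4a–H unsubstituted. C4a is then formylated and ring C is made through a chalcone, its asymmetric epoxidation and acid cyclisation.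

Key step: step 6

Remarks: flavonoid numbering is used (O1, C2, C3, C4, C4a, C5–C8, C8a; ring B primed); geranyl = (2E)-3,7-dimethylocta-2,6-dien-1-yl, prenyl = 3-methylbut-2-en-1-yl, MOM = methoxymethyl, TIPS = triisopropylsilyl.
Assumption: the (2R,3R) centres read from the target SMILES describe the 2,3-trans flavanonol, and the route is planned for that isomer.

Step 1
Reactants: 1 geranyl bromide; 2 diethyl malonate
Product: 3 diethyl 2-geranylmalonate
Conditions: NaH, 2 (2 equiv), THF, 0 °C → rt
Reagents that add atoms: none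
Why: Malonic ester alkylation, in which sodium diethyl malonate should displace the primary allylic bromide by SN2 at C1 without allylic transposition, the excess of malonate keeping dialkylation low.

Step 2
Reactants: 3 diethyl 2-geranylmalonate
Product: 5 (4E)-5,9-dimethyldeca-4,8-dienoic acid, via geranylmalonic acid 4 (not isolated)
Conditions: KOH, EtOH/H2O, reflux; 1 M HCl, 0 °C; pyridine, reflux
Reagents that add atoms: potassium hydroxide, [K+].[OH-]
Why: Saponification followed by thermal decarboxylation of the malonic acid through its cyclic transition state should leave the monoacid, pyridine keeping the medium non-acidic so that neither trisubstituted alkene is protonated.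

Step 3
Reactants: 5 (4E)-5,9-dimethyldeca-4,8-dienoic acid; 6 ethoxyacetylene
Product: 9 rac-3-ethoxy-4-geranylcyclobut-2-en-1-one, via acid chloride 7 (not isolated), via geranylketene 8 (not isolated)
Conditions: (COCl)2, cat. DMF, CH2Cl2, 0 °C → rt; evaporate; 6 (3 equiv), Et3N (slow addition), Et2O, 0 °C → rt
Reagents that add atoms: none
Why: The acid chloride should lose HCl to Et3N to give the aldoketene, which undergoes the polarity-controlled ketene–ynol ether [2+2] cycloaddition (CH terminus of 6 onto the ketene carbonyl carbon) to the 3-ethoxycyclobutenone, whose single stereocentre forms racemic and is erased in step 6.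

Step 4
Reactants: 10 4-methylpent-3-enoic acid
Product: 11 ethyl 4-methylpent-3-enoate
Conditions: EtI, K2CO3, DMF, rt
Reagents that add atoms: iodoethane, CCI
Why: SN2 O-alkylation of the carboxylate under basic conditions should give the ester while avoiding the acid-catalysed lactonisation onto the trisubstituted alkene that a Fischer esterification would risk.

Step 5
Reactants: 11 ethyl 4-methylpent-3-enoate
Product: 14 5-methyl-1-(triisopropylsilyloxy)hex-4-en-1-yne, via dibromomethyl ketone 12 (not isolated), via lithium ynolate 13 (not isolated)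
Conditions: CH2Br2, lithium 2,2,6,6-tetramethylpiperidide, THF, −78 °C; n-BuLi, −78 → 0 °C; i-Pr3SiCl, −78 °C → rt
Reagents that add atoms: dibromomethane, BrCBr; chlorotriisopropylsilane, CC(C)[Si](Cl)(C(C)C)C(C)C
Why: Kowalski ester homologation, in which LiCHBr2 should add to the ester, bromine–lithium exchange on the dibromomethyl ketone enolate triggers 1,2-shift of the 3-methylbut-2-enyl group to the ynolate, and the bulky silyl chloride traps it on oxygen.

Step 6
Reactants: 9 rac-3-ethoxy-4-geranylcyclobut-2-en-1-one; 14 5-methyl-1-(triisopropylsilyloxy)hex-4-en-1-yne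
Product: 19 3-ethoxy-2-geranyl-6-prenyl-5-(triisopropylsilyloxy)phenol, via vinylketene 15 (not isolated), via 4-vinylcyclobutenone 16 (not isolated), via dienylketene 17 (not isolated), via cyclohexadienone 18 (not isolated)
Conditions: 14 (1.3 equiv), PhMe, 80 °C then 110 °C, sealed tube, Ar
Reagents that add atoms: none
Why: At 80 °C cyclobutenone 9 should open by conrotatory 4π cleavage of its C1–C4 bond to vinylketene 15, whose carbonyl carbon is attacked by the nucleophilic, prenyl-bearing carbon of 14 in a [2+2] cycloaddition that forms C7–C8 and C4a–C8a and gives 4-vinylcyclobutenone 16. Further heating opens 16 to dienylketene 17, and ring A closes by thermal 6π electrocyclisation between the ketene carbon (C7) and the geranyl-bearing terminus (C6) to cyclohexadienone 18, which aromatises by tautomerisation so that the ketene oxygen becomes the free O7–H. The closest known reaction type is the thermal Danheiser benzannulation of cyclobutenones with siloxyalkynes. No stereocentre survives, because the racemic centre of 9 and the transient centres of 16 and 18 are erased on aromatisation. The selectivity needed is regiochemical and is secured by the matched polarity of the ketene (electrophilic at carbon) and the ynol ether (nucleophilic at its β-carbon), which places the silyloxy carbon next to C4a–H and the prenyl carbon next to the phenol, while the neutral thermal conditions leave the three trisubstituted alkenes alone.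

Step 7
Reactants: 19 3-ethoxy-2-geranyl-6-prenyl-5-(triisopropylsilyloxy)phenol
Product: 20 5-ethoxy-4-geranyl-2-prenylbenzene-1,3-diol
Conditions: Bu4NF, THF, 0 °C; H2O
Reagents that add atoms: none
Why: Fluoride-induced cleavage of the aryl Si–O bond should free O1, and O1 and O7 may be left free together because both are protected alike later, whereas O5 stays marked as its ethyl ether.

Step 8
Reactants: 20 5-ethoxy-4-geranyl-2-prenylbenzene-1,3-diol
Product: 21 2-ethoxy-3-geranyl-4,6-dihydroxy-5-prenylbenzaldehyde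
Conditions: MgCl2, Et3N, (CH2O)n, MeCN, reflux; 1 M HCl
Reagents that add atoms: paraformaldehyde (as formaldehyde), C=O
Why: Casnati–Skattebøl ortho-formylation, in which the magnesium phenoxide of O1 should deliver formaldehyde to C4a, the only unsubstituted ring carbon, and a second formaldehyde oxidises the benzylic alkoxide by hydride transfer under mildly basic conditions that spare the allyl chains.

Step 9
Reactants: 21 2-ethoxy-3-geranyl-4,6-dihydroxy-5-prenylbenzaldehyde
Product: 22 2-ethoxy-3-geranyl-4,6-bis(methoxymethoxy)-5-prenylbenzaldehyde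
Conditions: NaH, MeOCH2Cl, DMF, 0 °C → rt
Reagents that add atoms: chloromethyl methyl ether, COCCl
Why: Williamson-type alkylation of both sodium phenoxides with the reactive chloromethyl ether should cap O1 and O7 as base-stable acetals, which the aldol and epoxidation steps need and which one acid treatment removes at the end.

Step 10
Reactants: 22 2-ethoxy-3-geranyl-4,6-bis(methoxymethoxy)-5-prenylbenzaldehyde
Product: 23 rac-1-[2-ethoxy-3-geranyl-4,6-bis(methoxymethoxy)-5-prenylphenyl]ethan-1-ol
Conditions: MeMgBr, THF, 0 °C; H2O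
Reagents that add atoms: methylmagnesium bromide, C[Mg]Br
Why: Grignard addition to the non-enolisable aldehyde should give the secondary benzylic alcohol, whose new stereocentre is racemic and is removed in step 11.

Step 11
Reactants: 23 rac-1-[2-ethoxy-3-geranyl-4,6-bis(methoxymethoxy)-5-prenylphenyl]ethan-1-ol
Product: 24 1-[2-ethoxy-3-geranyl-4,6-bis(methoxymethoxy)-5-prenylphenyl]ethan-1-one
Conditions: Dess–Martin periodinane, NaHCO3, CH2Cl2, rt
Reagents that add atoms: none
Why: Dess–Martin oxidation under bicarbonate buffering should convert the hindered benzylic alcohol into the methyl ketone without free acid that could ionise the electron-rich benzylic position or cleave the acetals.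

Step 12
Reactants: 25 5-methoxyresorcinol
Product: 26 1-methoxy-3,5-bis(methoxymethoxy)benzene
Conditions: MeOCH2Cl, i-Pr2NEt, CH2Cl2, 0 °C → rt
Reagents that add atoms: chloromethyl methyl ether, COCCl
Why: O-Alkylation of both phenols with the chloromethyl ether and an amine base should give the bis-acetal, whose oxygens later direct the lithiation.

Step 13
Reactants: 26 1-methoxy-3,5-bis(methoxymethoxy)benzene
Product: 28 4-methoxy-2,6-bis(methoxymethoxy)benzaldehyde, via aryllithium 27 (not isolated)
Conditions: n-BuLi, TMEDA, THF, 0 °C; DMF, −78 °C → rt; H2O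
Reagents that add atoms: N,N-dimethylformamide, CN(C)C=O
Why: Directed ortho-metalation, in which the proton flanked by the two OCH2OMe groups is removed selectively through double coordination of lithium, and formylation of the aryllithium with DMF should give the 2,6-dioxygenated aldehyde.

Step 14
Reactants: 24 1-[2-ethoxy-3-geranyl-4,6-bis(methoxymethoxy)-5-prenylphenyl]ethan-1-one; 28 4-methoxy-2,6-bis(methoxymethoxy)benzaldehyde
Product: 30 (2E)-1-[2-ethoxy-3-geranyl-4,6-bis(methoxymethoxy)-5-prenylphenyl]-3-[4-methoxy-2,6-bis(methoxymethoxy)phenyl]prop-2-en-1-one, via aldol adduct 29 (not isolated)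
Conditions: KOH, EtOH, rt → 40 °C
Reagents that add atoms: none
Why: Claisen–Schmidt condensation, in which the potassium enolate of the methyl ketone should add to the non-enolisable aldehyde and E1cB dehydration of the aldol gives the thermodynamically favoured E-enone.

Step 15
Reactants: 30 the chalcone of step 14
Product: 31 [2-ethoxy-3-geranyl-4,6-bis(methoxymethoxy)-5-prenylphenyl]{(2R,3S)-3-[4-methoxy-2,6-bis(methoxymethoxy)phenyl]oxiran-2-yl}methanone
Conditions: poly-L-leucine, urea·H2O2, DBU, THF, rt
Reagents that add atoms: urea–hydrogen peroxide adduct, OO.NC(N)=O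
Why: Juliá–Colonna epoxidation (asymmetric Weitz–Scheffer reaction), in which hydroperoxide adds to the enone β-carbon at the helical L-peptide, a catalyst known to give (2R,3S)-chalcone oxides, the E-alkene fixes the trans relationship and the nucleophilic oxidant ignores the three isolated trisubstituted alkenes.

Step 16
Reactants: 31 the (2R,3S)-epoxy ketone of step 15
Product: 33 (2R,3R)-2-(2,6-dihydroxy-4-methoxyphenyl)-5-ethoxy-6-geranyl-3,7-dihydroxy-8-prenyl-2,3-dihydro-4H-chromen-4-one, via tetraphenol epoxide 32 (not isolated)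
Conditions: 3 M aq HCl, MeOH/THF, 40 °C
Reagents that add atoms: none
Why: Acid-mediated acetal cleavage and 6-endo epoxide opening, in which the freed O1–H should attack the benzylic epoxide carbon (activated by the ortho and para oxygens of ring B) with inversion to set C2 as R, C3 keeps the R configuration installed in step 15, and reversible ionisation at C2 funnels any cis isomer to the trans-diequatorial flavanonol.

Step 17
Reactants: 33 the 5-O-ethyl flavanonol of step 16
Product: 34 (2R,3R)-2-(2,6-dihydroxy-4-methoxyphenyl)-6-geranyl-3,5,7-trihydroxy-8-prenyl-2,3-dihydro-4H-chromen-4-one (target)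
Conditions: MgI2·OEt2, THF, reflux; H2O
Reagents that add atoms: none
Why: Chelation-assisted ether cleavage as known for 5-O-alkyl prenylflavanones with free phenols, in which magnesium bridging C4=O and O5 activates only the peri ethyl ether for SN2 attack of iodide at its CH2, so the unchelated 4'-methyl ether, the alkenes and both stereocentres should remain untouched.

Compound list
1 | geranyl bromide, (2E)-1-bromo-3,7-dimethylocta-2,6-diene | CC(C)=CCC/C(C)=C/CBr | starting material
2 | diethyl malonate | CCOC(=O)CC(=O)OCC | starting material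
3 | diethyl 2-geranylmalonate | CCOC(=O)C(C/C=C(\C)CCC=C(C)C)C(=O)OCC | intermediate
4 | geranylmalonic acid (in situ) | OC(=O)C(C/C=C(\C)CCC=C(C)C)C(=O)O | intermediate
5 | (4E)-5,9-dimethyldeca-4,8-dienoic acid | OC(=O)CC/C=C(\C)CCC=C(C)C | intermediate
6 | ethoxyacetylene | CCOC#C | starting material
7 | (4E)-5,9-dimethyldeca-4,8-dienoyl chloride (in situ) | ClC(=O)CC/C=C(\C)CCC=C(C)C | intermediate
8 | geranylketene, (4E)-5,9-dimethyldeca-1,4,8-trien-1-one (in situ) | O=C=CC/C=C(\C)CCC=C(C)C | intermediate
9 | rac-3-ethoxy-4-geranylcyclobut-2-en-1-one | CCOC1=CC(=O)C1C/C=C(\C)CCC=C(C)C | intermediate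
10 | 4-methylpent-3-enoic acid | CC(C)=CCC(=O)O | starting material
11 | ethyl 4-methylpent-3-enoate | CCOC(=O)CC=C(C)C | intermediate
12 | 1,1-dibromo-5-methylhex-4-en-2-one (in situ, as its lithium enolate) | CC(C)=CCC(=O)C(Br)Br | intermediate
13 | lithium 5-methylhex-4-en-1-yn-1-olate (in situ) | CC(C)=CCC#C[O-].[Li+] | intermediate
14 | 5-methyl-1-(triisopropylsilyloxy)hex-4-en-1-yne | CC(C)=CCC#CO[Si](C(C)C)(C(C)C)C(C)C | intermediate
15 | vinylketene, (3Z,6E)-3-ethoxy-7,11-dimethyldodeca-1,3,6,10-tetraen-1-one (in situ) | O=C=C/C(OCC)=C/C/C=C(\C)CCC=C(C)C | intermediate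
16 | rac-4-[(1Z,4E)-1-ethoxy-5,9-dimethyldeca-1,4,8-trien-1-yl]-2-prenyl-3-(triisopropylsilyloxy)cyclobut-2-en-1-one (in situ) | O=C1C(CC=C(C)C)=C(O[Si](C(C)C)(C(C)C)C(C)C)C1/C(OCC)=C/C/C=C(\C)CCC=C(C)C | intermediate
17 | dienylketene, (3E,5Z,8E)-5-ethoxy-9,13-dimethyl-2-prenyl-3-(triisopropylsilyloxy)tetradeca-1,3,5,8,12-pentaen-1-one (in situ) | O=C=C(CC=C(C)C)/C(O[Si](C(C)C)(C(C)C)C(C)C)=C\C(OCC)=C\C/C=C(\C)CCC=C(C)C | intermediate
18 | rac-5-ethoxy-6-geranyl-2-prenyl-3-(triisopropylsilyloxy)cyclohexa-2,4-dien-1-one (in situ) | O=C1C(CC=C(C)C)=C(O[Si](C(C)C)(C(C)C)C(C)C)C=C(OCC)C1C/C=C(\C)CCC=C(C)C | intermediate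
19 | 3-ethoxy-2-geranyl-6-prenyl-5-(triisopropylsilyloxy)phenol | Oc1c(CC=C(C)C)c(O[Si](C(C)C)(C(C)C)C(C)C)cc(OCC)c1C/C=C(\C)CCC=C(C)C | intermediate
20 | 5-ethoxy-4-geranyl-2-prenylbenzene-1,3-diol | Oc1cc(OCC)c(C/C=C(\C)CCC=C(C)C)c(O)c1CC=C(C)C | intermediate
21 | 2-ethoxy-3-geranyl-4,6-dihydroxy-5-prenylbenzaldehyde | O=Cc1c(OCC)c(C/C=C(\C)CCC=C(C)C)c(O)c(CC=C(C)C)c1O | intermediate
22 | 2-ethoxy-3-geranyl-4,6-bis(methoxymethoxy)-5-prenylbenzaldehyde | O=Cc1c(OCC)c(C/C=C(\C)CCC=C(C)C)c(OCOC)c(CC=C(C)C)c1OCOC | intermediate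
23 | rac-1-[2-ethoxy-3-geranyl-4,6-bis(methoxymethoxy)-5-prenylphenyl]ethan-1-ol | CC(O)c1c(OCC)c(C/C=C(\C)CCC=C(C)C)c(OCOC)c(CC=C(C)C)c1OCOC | intermediate
24 | 1-[2-ethoxy-3-geranyl-4,6-bis(methoxymethoxy)-5-prenylphenyl]ethan-1-one | CC(=O)c1c(OCC)c(C/C=C(\C)CCC=C(C)C)c(OCOC)c(CC=C(C)C)c1OCOC | intermediate
25 | 5-methoxyresorcinol, 5-methoxybenzene-1,3-diol | COc1cc(O)cc(O)c1 | starting material
26 | 1-methoxy-3,5-bis(methoxymethoxy)benzene | COCOc1cc(OC)cc(OCOC)c1 | intermediate
27 | [4-methoxy-2,6-bis(methoxymethoxy)phenyl]lithium (in situ) | [Li]c1c(OCOC)cc(OC)cc1OCOC | intermediate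
28 | 4-methoxy-2,6-bis(methoxymethoxy)benzaldehyde | O=Cc1c(OCOC)cc(OC)cc1OCOC | intermediate
29 | rac-1-[2-ethoxy-3-geranyl-4,6-bis(methoxymethoxy)-5-prenylphenyl]-3-hydroxy-3-[4-methoxy-2,6-bis(methoxymethoxy)phenyl]propan-1-one (in situ) | O=C(CC(O)c1c(OCOC)cc(OC)cc1OCOC)c1c(OCC)c(C/C=C(\C)CCC=C(C)C)c(OCOC)c(CC=C(C)C)c1OCOC | intermediate
30 | (2E)-1-[2-ethoxy-3-geranyl-4,6-bis(methoxymethoxy)-5-prenylphenyl]-3-[4-methoxy-2,6-bis(methoxymethoxy)phenyl]prop-2-en-1-one | O=C(/C=C/c1c(OCOC)cc(OC)cc1OCOC)c1c(OCC)c(C/C=C(\C)CCC=C(C)C)c(OCOC)c(CC=C(C)C)c1OCOC | intermediate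
31 | [2-ethoxy-3-geranyl-4,6-bis(methoxymethoxy)-5-prenylphenyl]{(2R,3S)-3-[4-methoxy-2,6-bis(methoxymethoxy)phenyl]oxiran-2-yl}methanone | O=C([C@@H]1O[C@H]1c1c(OCOC)cc(OC)cc1OCOC)c1c(OCC)c(C/C=C(\C)CCC=C(C)C)c(OCOC)c(CC=C(C)C)c1OCOC | intermediate
32 | [(2R,3S)-3-(2,6-dihydroxy-4-methoxyphenyl)oxiran-2-yl](2-ethoxy-3-geranyl-4,6-dihydroxy-5-prenylphenyl)methanone (in situ) | O=C([C@@H]1O[C@H]1c1c(O)cc(OC)cc1O)c1c(OCC)c(C/C=C(\C)CCC=C(C)C)c(O)c(CC=C(C)C)c1O | intermediate
33 | (2R,3R)-2-(2,6-dihydroxy-4-methoxyphenyl)-5-ethoxy-6-geranyl-3,7-dihydroxy-8-prenyl-2,3-dihydro-4H-chromen-4-one | COc1cc(O)c([C@H]2Oc3c(CC=C(C)C)c(O)c(C/C=C(\C)CCC=C(C)C)c(OCC)c3C(=O)[C@@H]2O)c(O)c1 | intermediate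
34 | (2R,3R)-2-(2,6-dihydroxy-4-methoxyphenyl)-6-geranyl-3,5,7-trihydroxy-8-prenyl-2,3-dihydro-4H-chromen-4-one | COc1cc(O)c([C@H]2Oc3c(CC=C(C)C)c(O)c(C/C=C(\C)CCC=C(C)C)c(O)c3C(=O)[C@@H]2O)c(O)c1 | target

Total step count: 17.
Longest linear sequence: 13 steps from geranyl bromide (steps 1, 2, 3, 6, 7, 8, 9, 10, 11, 14, 15, 16, 17).

Steps most likely to fail

Step 6. The vinylketene, unsubstituted next to its carbonyl, may dimerise or acylate the product phenol before the alkyne intercepts it, or the alkoxy-substituted cyclobutenone may resist 4π opening below the temperature at which the siloxyalkyne starts to degrade. The fallback makes the same vinylketene 15 at ambient temperature by 1,4-dehydrochlorination and bypasses the cyclobutenone. It sets out from geranyl bromide 1, which would alkylate the dianion of ethyl acetoacetate (NaH then n-BuLi, THF, 0 °C) at the terminal carbon to give ethyl (6E)-7,11-dimethyl-3-oxododeca-6,10-dienoate F1. Enol ether formation with HC(OEt)3 and catalytic TsOH in EtOH should give ethyl (2E,6E)-3-ethoxy-7,11-dimethyldodeca-2,6,10-trienoate F2, and saponification (KOH, EtOH/H2O) the acid (2E,6E)-3-ethoxy-7,11-dimethyldodeca-2,6,10-trienoic acid F3. Oxalyl chloride would convert it into (2E,6E)-3-ethoxy-7,11-dimethyldodeca-2,6,10-trienoyl chloride F4. Slow addition of F4 to Et3N and siloxyalkyne 14 in toluene (25 → 80 °C) should generate 15 by γ-deprotonation, and 15 enters the same [2+2], 4π-opening and 6π-closure sequence, coming back to the route at phenol 19.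

Step 15. Four ortho substituents and the electron-rich ring B may slow hydroperoxide addition and loosen the fit to the peptide, so that conversion stalls or facial selectivity is poor. The fallback gives up catalytic control and resolves instead. It sets out from chalcone 30, which a Weitz–Scheffer epoxidation (H2O2, NaOH, MeOH/THF) would convert into the racemic trans-epoxy ketone F5. The acid treatment of step 16 should then give the racemic trans-5-O-ethylflavanonol F6, in which the relative configuration is still governed by the epoxide. Preparative HPLC on an amylose tris(3,5-dimethylphenylcarbamate) phase would separate the enantiomers, and the (2R,3R) enantiomer is compound 33, where the route is rejoined.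

Step 16. Several processes may compete when acetal cleavage and epoxide opening run together: 1,2-aroyl shift from the benzylic cation, capture of that cation by a neighbouring acetal oxygen of ring B, acid-promoted chroman formation between O7–H and an allyl chain, and intermolecular arylation of the cation. The fallback separates the three events and keeps protic mineral acid out. It sets out from epoxide 31, which pyridinium p-toluenesulfonate in MeOH at 0 °C should open at the benzylic carbon to the (2R)-2-hydroxy-3-methoxy ketone F7 (C3 epimers, acetals intact). The four aryl acetals would then be removed under aprotic conditions (Me3SiOTf, 2,2′-bipyridyl, CH2Cl2, 0 °C, then H2O) to give the tetraphenol (2R)-2-hydroxy-3-methoxy ketone F8. Warming F8 with pyridinium p-toluenesulfonate in MeCN (50 °C) should close ring C by displacement of methanol at the benzylic carbon under thermodynamic control, returning to the route at compound 33.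

Further compounds
F1 | step 6 | ethyl (6E)-7,11-dimethyl-3-oxododeca-6,10-dienoate | CCOC(=O)CC(=O)CC/C=C(\C)CCC=C(C)C
F2 | step 6 | ethyl (2E,6E)-3-ethoxy-7,11-dimethyldodeca-2,6,10-trienoate | CCOC(=O)/C=C(/OCC)CC/C=C(\C)CCC=C(C)C
F3 | step 6 | (2E,6E)-3-ethoxy-7,11-dimethyldodeca-2,6,10-trienoic acid | OC(=O)/C=C(/OCC)CC/C=C(\C)CCC=C(C)C
F4 | step 6 | (2E,6E)-3-ethoxy-7,11-dimethyldodeca-2,6,10-trienoyl chloride | ClC(=O)/C=C(/OCC)CC/C=C(\C)CCC=C(C)C
F5 | step 15 | racemic trans-epoxy ketone, 1:1 mixture of 31 and its (2S,3R) enantiomer | O=C([C@@H]1O[C@H]1c1c(OCOC)cc(OC)cc1OCOC)c1c(OCC)c(C/C=C(\C)CCC=C(C)C)c(OCOC)c(CC=C(C)C)c1OCOC.O=C([C@H]1O[C@@H]1c1c(OCOC)cc(OC)cc1OCOC)c1c(OCC)c(C/C=C(\C)CCC=C(C)C)c(OCOC)c(CC=C(C)C)c1OCOC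
F6 | step 15 | racemic trans-5-O-ethylflavanonol, 1:1 mixture of 33 and its (2S,3S) enantiomer | COc1cc(O)c([C@H]2Oc3c(CC=C(C)C)c(O)c(C/C=C(\C)CCC=C(C)C)c(OCC)c3C(=O)[C@@H]2O)c(O)c1.COc1cc(O)c([C@@H]2Oc3c(CC=C(C)C)c(O)c(C/C=C(\C)CCC=C(C)C)c(OCC)c3C(=O)[C@H]2O)c(O)c1
F7 | step 16 | (2R)-1-[2-ethoxy-3-geranyl-4,6-bis(methoxymethoxy)-5-prenylphenyl]-2-hydroxy-3-methoxy-3-[4-methoxy-2,6-bis(methoxymethoxy)phenyl]propan-1-one (C3 epimers) | O=C([C@H](O)C(OC)c1c(OCOC)cc(OC)cc1OCOC)c1c(OCC)c(C/C=C(\C)CCC=C(C)C)c(OCOC)c(CC=C(C)C)c1OCOC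
F8 | step 16 | (2R)-3-(2,6-dihydroxy-4-methoxyphenyl)-1-(2-ethoxy-3-geranyl-4,6-dihydroxy-5-prenylphenyl)-2-hydroxy-3-methoxypropan-1-one (C3 epimers) | O=C([C@H](O)C(OC)c1c(O)cc(OC)cc1O)c1c(OCC)c(C/C=C(\C)CCC=C(C)C)c(O)c(CC=C(C)C)c1O
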